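**Retrosynthetic overview**
1. Target ⇐ its primary O‑benzyl ether (hydrogenolysis). The unsubstituted indol‑3‑yl ring is built last, by Fischer indolisation of a γ‑lactol with phenylhydrazine; the lactol ring oxygen becomes the secondary OH.
2. γ‑Lactol ⇐ cis‑4‑(indol‑2‑yl)‑5‑(benzyloxymethyl)‑γ‑butyrolactone, by a reduction that spares the acetate.
3. Key disconnection (C1–C2 of the diol chain): cis‑lactone ⇐ 3‑(indol‑2‑yl)acrolein + benzyloxyacetaldehyde. A chiral carbene catalyst makes the enal β‑carbon a homoenolate nucleophile that attacks the aldehyde carbon; both stereocentres are set in this bond formation.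
4. Enal ⇐ tryptophol acetate, by C2 bromination and Heck vinylation with acrolein diethyl acetal.
5. Ring order: tryptophol indole bought intact → γ‑lactone ring (key step) → second indole ring (Fischer).

Assumption: the (5aS,10bR) antipode of the aminoindanol‑derived N‑mesityl triazolium salt is taken to give the (4S,5S) lactone; if the first run shows the opposite sense, its mirror‑image salt is used and nothing else changes.

The target is (1S,2S) at the propyl chain (C1 = bis‑indolyl methine, C2 = secondary carbinol). This corresponds to a cis‑(4S,5S) lactone, in which the ring CH2–C(=O) unit later becomes the indol‑3‑yl group.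

**Step 1**
Reactants: 1 tryptophol (2‑(1H‑indol‑3‑yl)ethan‑1‑ol)
Product: 2 2‑(1H‑indol‑3‑yl)ethyl acetate
Conditions: Ac2O (1.2 equiv), pyridine, CH2Cl2, 0 °C to rt
Reagents that add atoms: acetic anhydride, CC(=O)OC(C)=O
Why: O‑acylation of the primary alcohol (nucleophilic acyl substitution); the weakly nucleophilic indole N–H is not acylated under these mild conditions.

**Step 2**
Reactants: 2 2‑(1H‑indol‑3‑yl)ethyl acetate
Product: 3 2‑(2‑bromo‑1H‑indol‑3‑yl)ethyl acetate
Conditions: NBS (1.05 equiv), CH2Cl2, 0 °C, dark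
Reagents that add atoms: N‑bromosuccinimide, O=C1CCC(=O)N1Br
Why: electrophilic aromatic bromination of a 3‑substituted indole; attack at C3 followed by 1,2‑shift of bromine and rearomatisation delivers the 2‑bromo compound.

**Step 3**
Reactants: 3 2‑(2‑bromo‑1H‑indol‑3‑yl)ethyl acetate; 4 acrolein diethyl acetal (3,3‑diethoxyprop‑1‑ene)
Product: 6 2‑{2‑[(E)‑3‑oxoprop‑1‑en‑1‑yl]‑1H‑indol‑3‑yl}ethyl acetate, via diethyl acetal 5 (not isolated)
Conditions: Pd(OAc)2 (3 mol %), nBu4NOAc (2 equiv), K2CO3 (1.5 equiv), KCl (1 equiv), DMF, 90 °C; then 2 M HCl, rt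
Reagents that add atoms: water, O
Why: Mizoroki–Heck vinylation (oxidative addition of the C–Br bond to zerovalent palladium, syn insertion, β‑hydride elimination to the E alkene) followed by acetal hydrolysis, the established route from aryl bromides to cinnamaldehydes.

**Step 4 (key step)**
Reactants: 6 2‑{2‑[(E)‑3‑oxoprop‑1‑en‑1‑yl]‑1H‑indol‑3‑yl}ethyl acetate; 7 benzyloxyacetaldehyde
Product: 8 2‑{2‑[(2S,3S)‑2‑[(benzyloxy)methyl]‑5‑oxooxolan‑3‑yl]‑1H‑indol‑3‑yl}ethyl acetate (cis‑(4S,5S)‑γ‑butyrolactone)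
Conditions: (5aS,10bR)‑2‑mesityl‑5a,10b‑dihydro‑4H,6H‑indeno[2,1‑b][1,2,4]triazolo[4,3‑d][1,4]oxazin‑2‑ium chloride (10 mol %), DBU (20 mol %), 7 (2 equiv), 4 Å MS, THF, 0 °C to rt, 6 added over 4 h
Reagents that add atoms: none
Why: Proposed new method: the carbene adds to the aldehyde of 6 and a proton shift gives the extended Breslow intermediate, whose β‑carbon (a homoenolate, normally the electrophilic end of the enal) attacks the electrophilic carbonyl carbon of 7, after which the new alkoxide closes onto the acyl azolium to release the lactone and the carbene; the cis relationship follows the known cis preference of this annulation and the aminoindanol backbone shields one face of the homoenolate, so both stereocentres (4S,5S) are set in the C–C bond‑forming event; the closest known reaction type is the N‑heterocyclic‑carbene‑catalysed homoenolate [3+2] annulation of cinnamaldehydes with aldehydes to cis‑γ‑butyrolactones, extended here to a 2‑indolyl enal, an α‑alkoxy aliphatic acceptor and high enantiocontrol.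

**Step 5**
Reactants: 8 cis‑(4S,5S)‑lactone
Product: 9 2‑{2‑[(2S,3S)‑2‑[(benzyloxy)methyl]‑5‑hydroxyoxolan‑3‑yl]‑1H‑indol‑3‑yl}ethyl acetate (lactol, anomeric mixture)
Conditions: Sia2BH (4 equiv, made from BH3·THF and 2‑methylbut‑2‑ene), THF, 0 °C to rt; then MeOH/H2O
Reagents that add atoms: none
Why: chemoselective hydride reduction; disiamylborane reduces γ‑lactones to lactols but leaves acyclic esters such as the acetate untouched (as in reductions of acylated aldonolactones), and neither stereocentre is involved.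

**Step 6**
Reactants: 9 lactol; 10 phenylhydrazine
Product: 12 2‑{2‑[(1S,2S)‑3‑(benzyloxy)‑2‑hydroxy‑1‑(1H‑indol‑3‑yl)propyl]‑1H‑indol‑3‑yl}ethyl acetate, via phenylhydrazone 11 (not isolated)
Conditions: PhNHNH2 (1.1 equiv), AcOH, rt 1 h, then 80–90 °C 2 h
Reagents that add atoms: none
Why: Fischer indole synthesis in its tryptophol‑forming variant; the open hydroxy‑aldehyde form of the lactol gives the hydrazone, [3,3]‑rearrangement at the only α‑CH2 and loss of ammonia build the 3‑substituted indole, the former ring oxygen is released as the C2 hydroxyl, and C1 (β to the hydrazone carbon) cannot epimerise through the ene‑hydrazine.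

**Step 7**
Reactants: 12 benzyl ether
Product: 13 Colletotryptin C, 2‑{2‑[(1S,2S)‑2,3‑dihydroxy‑1‑(1H‑indol‑3‑yl)propyl]‑1H‑indol‑3‑yl}ethyl acetate
Conditions: H2 (1 atm), 10% Pd/C, EtOAc/EtOH, rt
Reagents that add atoms: none
Why: hydrogenolysis of the benzyl ether under neutral conditions, which leaves the acetate, both indoles and both stereocentres untouched.

**Compound list**
1 | tryptophol, 2‑(1H‑indol‑3‑yl)ethan‑1‑ol | OCCc1c[nH]c2ccccc12 | starting material
2 | 2‑(1H‑indol‑3‑yl)ethyl acetate | CC(=O)OCCc1c[nH]c2ccccc12 | intermediate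
3 | 2‑(2‑bromo‑1H‑indol‑3‑yl)ethyl acetate | CC(=O)OCCc1c(Br)[nH]c2ccccc12 | intermediate
4 | acrolein diethyl acetal, 3,3‑diethoxyprop‑1‑ene | C=CC(OCC)OCC | starting material
5 | 2‑{2‑[(E)‑3,3‑diethoxyprop‑1‑en‑1‑yl]‑1H‑indol‑3‑yl}ethyl acetate | CC(=O)OCCc1c(/C=C/C(OCC)OCC)[nH]c2ccccc12 | intermediate (not isolated)
6 | 2‑{2‑[(E)‑3‑oxoprop‑1‑en‑1‑yl]‑1H‑indol‑3‑yl}ethyl acetate | CC(=O)OCCc1c(/C=C/C=O)[nH]c2ccccc12 | intermediate
7 | benzyloxyacetaldehyde | O=CCOCc1ccccc1 | starting material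
8 | 2‑{2‑[(2S,3S)‑2‑[(benzyloxy)methyl]‑5‑oxooxolan‑3‑yl]‑1H‑indol‑3‑yl}ethyl acetate | CC(=O)OCCc1c([C@@H]2CC(=O)O[C@@H]2COCc3ccccc3)[nH]c4ccccc14 | intermediate
9 | 2‑{2‑[(2S,3S)‑2‑[(benzyloxy)methyl]‑5‑hydroxyoxolan‑3‑yl]‑1H‑indol‑3‑yl}ethyl acetate (anomers) | CC(=O)OCCc1c([C@@H]2CC(O)O[C@@H]2COCc3ccccc3)[nH]c4ccccc14 | intermediate
10 | phenylhydrazine | NNc1ccccc1 | starting material
11 | 2‑{2‑[(2S,3S,5E)‑1‑(benzyloxy)‑2‑hydroxy‑5‑(2‑phenylhydrazinylidene)pentan‑3‑yl]‑1H‑indol‑3‑yl}ethyl acetate | CC(=O)OCCc1c([C@H](C/C=N/Nc2ccccc2)[C@H](O)COCc3ccccc3)[nH]c4ccccc14 | intermediate (not isolated)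
12 | 2‑{2‑[(1S,2S)‑3‑(benzyloxy)‑2‑hydroxy‑1‑(1H‑indol‑3‑yl)propyl]‑1H‑indol‑3‑yl}ethyl acetate | CC(=O)OCCc1c([C@H](c2c[nH]c3ccccc23)[C@H](O)COCc4ccccc4)[nH]c5ccccc15 | intermediate
13 | Colletotryptin C | CC(=O)OCCc1c([C@H](c2c[nH]c3ccccc23)[C@H](O)CO)[nH]c2ccccc12 | target

**Totals**
Total steps: 7. Longest linear sequence: 7 (from tryptophol 1; 4, 7 and 10 are bought).

**Steps most likely to fail**

Step 4 (key annulation). The risks are protonation of the homoenolate followed by acylation of the indole nitrogen, self‑annulation of 6, acyl‑anion side reactions of 7, and modest cis/trans ratio or enantiomeric excess with an aliphatic acceptor. Fallback, setting out from 6 and returning at 13: Luche reduction (NaBH4, CeCl3·7H2O, MeOH, −40 °C) gives the allylic alcohol 2‑{2‑[(E)‑3‑hydroxyprop‑1‑en‑1‑yl]‑1H‑indol‑3‑yl}ethyl acetate F1. Sharpless asymmetric epoxidation (Ti(OiPr)4, D‑(−)‑diethyl tartrate, tBuOOH, 4 Å MS, CH2Cl2, −25 °C) gives the trans epoxy alcohol 2‑{2‑[(2R,3R)‑3‑(hydroxymethyl)oxiran‑2‑yl]‑1H‑indol‑3‑yl}ethyl acetate F2. Without isolation, indole is added and opens the epoxide at the indolyl‑bearing carbon with inversion (Ti(OiPr)4‑assisted), which gives 13 directly. Inversion may be eroded if the opening goes through a free cation.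

Step 5 (lactone to lactol beside an acetate). The risks are partial loss of the acetate and slow reduction of the hindered cis‑lactone. Fallback, setting out from 8 and returning at 12: reduce both esters with iBu2AlH (3.5 equiv, CH2Cl2, −78 °C) to (4S,5S)‑5‑[(benzyloxy)methyl]‑4‑[3‑(2‑hydroxyethyl)‑1H‑indol‑2‑yl]oxolan‑2‑ol F3. Fischer indolisation with 10 in AcOH then passes through the phenylhydrazone (2S,3S,5E)‑1‑(benzyloxy)‑3‑[3‑(2‑hydroxyethyl)‑1H‑indol‑2‑yl]‑5‑(2‑phenylhydrazinylidene)pentan‑2‑ol F4 to the diol (2S,3S)‑1‑(benzyloxy)‑3‑[3‑(2‑hydroxyethyl)‑1H‑indol‑2‑yl]‑3‑(1H‑indol‑3‑yl)propan‑2‑ol F5. The unhindered primary alcohol of F5 is then acetylated selectively (vinyl acetate, Candida antarctica lipase B, or Ac2O/2,4,6‑collidine at −40 °C) to give 12.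

Step 6 (Fischer indolisation). The risks are cyclisation of the aldehyde or hydrazone onto the neighbouring indole N–H, oxa‑Pictet–Spengler reaction of the product with unreacted aldehyde, and acid‑induced scrambling of the bis‑indolyl methine. Fallback, setting out from 9 and returning at 12: condense 9 with 2‑iodoaniline to the imine 2‑{2‑[(2S,3S,5E)‑1‑(benzyloxy)‑2‑hydroxy‑5‑[(2‑iodophenyl)imino]pentan‑3‑yl]‑1H‑indol‑3‑yl}ethyl acetate F6. Its enamine tautomer is closed by an intramolecular Heck reaction (Pd(OAc)2, DABCO, DMF, 85 °C) under non‑acidic conditions to give 12.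

**Further compounds**
F1 | step 4 | 2‑{2‑[(E)‑3‑hydroxyprop‑1‑en‑1‑yl]‑1H‑indol‑3‑yl}ethyl acetate | CC(=O)OCCc1c(/C=C/CO)[nH]c2ccccc12
F2 | step 4 | 2‑{2‑[(2R,3R)‑3‑(hydroxymethyl)oxiran‑2‑yl]‑1H‑indol‑3‑yl}ethyl acetate | CC(=O)OCCc1c([C@H]2O[C@@H]2CO)[nH]c3ccccc13
F3 | step 5 | (4S,5S)‑5‑[(benzyloxy)methyl]‑4‑[3‑(2‑hydroxyethyl)‑1H‑indol‑2‑yl]oxolan‑2‑ol | OCCc1c([C@@H]2CC(O)O[C@@H]2COCc3ccccc3)[nH]c4ccccc14
F4 | step 5 | (2S,3S,5E)‑1‑(benzyloxy)‑3‑[3‑(2‑hydroxyethyl)‑1H‑indol‑2‑yl]‑5‑(2‑phenylhydrazinylidene)pentan‑2‑ol | OCCc1c([C@H](C/C=N/Nc2ccccc2)[C@H](O)COCc3ccccc3)[nH]c4ccccc14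
F5 | step 5 | (2S,3S)‑1‑(benzyloxy)‑3‑[3‑(2‑hydroxyethyl)‑1H‑indol‑2‑yl]‑3‑(1H‑indol‑3‑yl)propan‑2‑ol | OCCc1c([C@H](c2c[nH]c3ccccc23)[C@H](O)COCc4ccccc4)[nH]c5ccccc15
F6 | step 6 | 2‑{2‑[(2S,3S,5E)‑1‑(benzyloxy)‑2‑hydroxy‑5‑[(2‑iodophenyl)imino]pentan‑3‑yl]‑1H‑indol‑3‑yl}ethyl acetate | CC(=O)OCCc1c([C@H](C/C=N/c2ccccc2I)[C@H](O)COCc3ccccc3)[nH]c4ccccc14
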